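## Retrosynthetic overview

1. The only ring made is the 18-membered macrocycle. It is closed late by oxidative phenol C–O coupling: the ring A phenol oxygen is joined to the carbon ortho to the OH of the ring D para-alkylphenol (para blocked, both ortho sites equivalent, so one regiochemical outcome).
2. Halogens assign the roles: ring D as the more easily oxidised 2,6-dibromophenol, ring A as the 2,6-dichlorophenol O-nucleophile. One hydrogenolysis removes the three remaining halogens, then BBr3 frees the ring B catechol.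
3. The seco-bisphenol comes from two B-alkyl Suzuki couplings: bridge C–D from 4-acetoxystyrene, bridge A–B from the ring B styrene and 4-bromo-2,6-dichlorophenol.
4. The crowded ring B–O–ring C ether, whose site on ring B cannot be steered by oxidation, is set first by Ullmann coupling of 2-bromo-3,4-dimethoxybenzaldehyde with 3-chlorophenol. The four benzene rings are bought.

Assumption: the target has no stereocentre and its macrocycle is conformationally mobile, so it is achiral and there is no enantiomer to select.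

## Route

Step 1
Reactants: 1 2-bromo-3,4-dimethoxybenzaldehyde; 2 3-chlorophenol
Product: 3 2-(3-chlorophenoxy)-3,4-dimethoxybenzaldehyde
Conditions: CuI (10 mol %), N,N-dimethylglycine hydrochloride (30 mol %), Cs2CO3 (2.5 equiv), dioxane, 100 °C
Reagents that add atoms: none
Why: Ullmann diaryl ether synthesis, in which the ortho-formyl group activates the hindered C-2 bromide of 1 toward copper-mediated substitution by the phenoxide of 2 while the aryl chloride of 2 stays inert.

Step 2
Reactants: 3 2-(3-chlorophenoxy)-3,4-dimethoxybenzaldehyde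
Product: 4 2-(3-chlorophenoxy)-1-ethenyl-3,4-dimethoxybenzene
Conditions: Ph3PCH3Br (1.3 equiv), KOtBu (1.25 equiv), THF, 0 °C to rt
Reagents that add atoms: methyltriphenylphosphonium bromide, C[P+](c1ccccc1)(c1ccccc1)c1ccccc1.[Br-]
Why: Wittig methylenation with the unstabilised ylide converts the electron-rich aldehyde into the styrene needed for the later bridge, and no stereocentre is created.

Step 3
Reactants: 4 2-(3-chlorophenoxy)-1-ethenyl-3,4-dimethoxybenzene; 5 4-ethenylphenyl acetate
Product: 8 4-[2-[3-(6-ethenyl-2,3-dimethoxyphenoxy)phenyl]ethyl]phenol, via alkylborane 6 (not isolated), via aryl acetate 7 (not isolated)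
Conditions: 5 (1.3 equiv), 9-BBN (1.25 equiv), THF, 0 °C to rt, 4 h; then 4, Pd(OAc)2 (3 mol %), SPhos (6 mol %), 3 M aq K3PO4, 65 °C, 16 h
Reagents that add atoms: none
Why: Anti-Markovnikov hydroboration of styrene 5 followed by B-alkyl Suzuki–Miyaura coupling at the aryl chloride of 4 (made reactive by SPhos) gives the saturated C–D bridge directly, the hot aqueous phosphate hydrolyses the aryl acetate, and the vinyl group of 4 survives because no B–H is left when it is added.

Step 4
Reactants: 8 4-[2-[3-(6-ethenyl-2,3-dimethoxyphenoxy)phenyl]ethyl]phenol; 9 4-bromo-2,6-dichlorophenol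
Product: 11 2,6-dichloro-4-[2-[2-[3-[2-(4-hydroxyphenyl)ethyl]phenoxy]-3,4-dimethoxyphenyl]ethyl]phenol, via alkylborane 10 (not isolated)
Conditions: 9-BBN (2.3 equiv), THF, rt; then 9 (1.2 equiv), Pd(dppf)Cl2 (5 mol %), 3 M aq K3PO4, THF–DMF, 65 °C
Reagents that add atoms: none
Why: Hydroboration of the ring B styrene and B-alkyl Suzuki–Miyaura coupling at the C–Br bond of 9 (its two C–Cl bonds are inert to the dppf catalyst) attaches ring A with its chlorine auxiliaries already in place.

Step 5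
Reactants: 11 2,6-dichloro-4-[2-[2-[3-[2-(4-hydroxyphenyl)ethyl]phenoxy]-3,4-dimethoxyphenyl]ethyl]phenol
Product: 12 2,6-dibromo-4-[2-[3-[6-[2-(3,5-dichloro-4-hydroxyphenyl)ethyl]-2,3-dimethoxyphenoxy]phenyl]ethyl]phenol
Conditions: NBS (2.05 equiv), iPr2NH (10 mol %), CH2Cl2, 0 °C
Reagents that add atoms: N-bromosuccinimide, O=C1CCC(=O)N1Br
Why: Amine-catalysed ortho-bromination of a phenol (electrophilic aromatic substitution) dibrominates only ring D, because both ortho positions of the ring A phenol are blocked by chlorine and aryl ethers do not react under these conditions.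

Step 6
Reactants: 12 2,6-dibromo-4-[2-[3-[6-[2-(3,5-dichloro-4-hydroxyphenyl)ethyl]-2,3-dimethoxyphenoxy]phenyl]ethyl]phenol
Product: 14 marchantin H ring B di-O-methyl ether carrying Br on ring D ortho to the OH plus Cl at both ring A positions ortho to the ether oxygen, via methoxydienone 13 (not isolated)
Conditions: Tl(NO3)3·3H2O (1.2 equiv), MeOH–THF 4:1, 1 mM, −20 °C, 20 min; then Zn dust (20 equiv), AcOH, 0 °C to rt
Reagents that add atoms: none
Why: Oxidative phenol coupling of an o,o'-dihalophenol pair by trivalent thallium, in which the more easily oxidised dibromophenol (ring D) becomes a phenoxonium ion, the dichlorophenol oxygen (ring A) attacks its bromine-bearing ortho carbon with loss of bromide, solvent methanol caps C-4 to give dienone 13, and zinc reduces 13 back to the phenol with loss of methanol; the halogens suppress C–C coupling and the transient C-4 stereocentre disappears.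

Step 7
Reactants: 14 bromodichloro macrocycle
Product: 15 marchantin H ring B di-O-methyl ether (ring D phenol free)
Conditions: H2 (1 atm), 10% Pd/C, NaOAc (5 equiv), MeOH–EtOAc, rt
Reagents that add atoms: none
Why: Catalytic hydrodehalogenation over palladium with acetate as acid scavenger removes the one C–Br and two C–Cl bonds without touching the diaryl ethers.

Step 8
Reactants: 15 marchantin H ring B di-O-methyl ether
Product: 16 marchantin H
Conditions: BBr3 (6 equiv), CH2Cl2, −78 °C to 0 °C; then H2O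
Reagents that add atoms: none
Why: Lewis-acid cleavage of aryl methyl ethers by BBr3 frees the ring B catechol, while diaryl ethers are stable to the reagent.

## Compound list

1 | 2-bromo-3,4-dimethoxybenzaldehyde | O=Cc1ccc(OC)c(OC)c1Br | starting material
2 | 3-chlorophenol | Oc1cccc(Cl)c1 | starting material
3 | 2-(3-chlorophenoxy)-3,4-dimethoxybenzaldehyde | O=Cc1ccc(OC)c(OC)c1Oc1cccc(Cl)c1 | intermediate
4 | 2-(3-chlorophenoxy)-1-ethenyl-3,4-dimethoxybenzene | C=Cc1ccc(OC)c(OC)c1Oc1cccc(Cl)c1 | intermediate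
5 | 4-ethenylphenyl acetate (4-acetoxystyrene) | CC(=O)Oc1ccc(C=C)cc1 | starting material
6 | alkylborane: 4-[2-(9-borabicyclo[3.3.1]nonan-9-yl)ethyl]phenyl acetate | CC(=O)Oc1ccc(CCB2C3CCCC2CCC3)cc1 | intermediate
7 | aryl acetate: 4-[2-[3-(6-ethenyl-2,3-dimethoxyphenoxy)phenyl]ethyl]phenyl acetate | CC(=O)Oc1ccc(CCc2cccc(Oc3c(C=C)ccc(OC)c3OC)c2)cc1 | intermediate
8 | 4-[2-[3-(6-ethenyl-2,3-dimethoxyphenoxy)phenyl]ethyl]phenol | Oc1ccc(CCc2cccc(Oc3c(C=C)ccc(OC)c3OC)c2)cc1 | intermediate
9 | 4-bromo-2,6-dichlorophenol | Oc1c(Cl)cc(Br)cc1Cl | starting material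
10 | alkylborane: 4-[2-[3-[6-[2-(9-borabicyclo[3.3.1]nonan-9-yl)ethyl]-2,3-dimethoxyphenoxy]phenyl]ethyl]phenol | Oc1ccc(CCc2cccc(Oc3c(CCB4C5CCCC4CCC5)ccc(OC)c3OC)c2)cc1 | intermediate
11 | 2,6-dichloro-4-[2-[2-[3-[2-(4-hydroxyphenyl)ethyl]phenoxy]-3,4-dimethoxyphenyl]ethyl]phenol | Oc1ccc(CCc2cccc(Oc3c(CCc4cc(Cl)c(O)c(Cl)c4)ccc(OC)c3OC)c2)cc1 | intermediate
12 | 2,6-dibromo-4-[2-[3-[6-[2-(3,5-dichloro-4-hydroxyphenyl)ethyl]-2,3-dimethoxyphenoxy]phenyl]ethyl]phenol | Oc1c(Br)cc(CCc2cccc(Oc3c(CCc4cc(Cl)c(O)c(Cl)c4)ccc(OC)c3OC)c2)cc1Br | intermediate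
13 | methoxydienone: macrocycle 14 with ring D as a 2-aryloxy-6-bromo-4-methoxycyclohexa-2,5-dien-1-one whose C-4 carries the CH2CH2 bridge (racemic at C-4) | O=C1C(Br)=CC2(OC)C=C1Oc1c(Cl)cc(cc1Cl)CCc1ccc(OC)c(OC)c1Oc1cccc(c1)CC2 | intermediate
14 | marchantin H ring B di-O-methyl ether carrying Br on ring D ortho to the OH plus Cl at both ring A positions ortho to the ether oxygen | Oc1c(Br)cc2cc1Oc1c(Cl)cc(cc1Cl)CCc1ccc(OC)c(OC)c1Oc1cccc(c1)CC2 | intermediate
15 | marchantin H ring B di-O-methyl ether (ring D phenol free) | Oc1ccc2cc1Oc1ccc(cc1)CCc1ccc(OC)c(OC)c1Oc1cccc(c1)CC2 | intermediate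
16 | marchantin H (achiral) | Oc1ccc2cc1Oc1ccc(cc1)CCc1ccc(O)c(O)c1Oc1cccc(c1)CC2 | target

## Step count and risks

Total step count: 8. Longest linear sequence: 8 steps (1 to 16); compounds 2, 5 and 9 are bought and enter directly.

The three steps most likely to fail:

**Step 6 (oxidative macrocyclisation).** The precedent for this coupling is in more rigid, peptide-type ring systems; here the chain is flexible, so oligomers, methanol trapping without C–O bond formation, or attack by the electron-rich ring B are all possible. If it fails, the same ring A–O–ring D bond is closed by intramolecular Ullmann etherification. This fallback sets out from 8 and bypasses steps 4 to 7.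
- NBS (1.0 equiv), iPr2NH (cat.), CH2Cl2, −20 °C brominates once ortho to the ring D hydroxyl and gives 2-bromo-4-[2-[3-(6-ethenyl-2,3-dimethoxyphenoxy)phenyl]ethyl]phenol F1.
- MeI, K2CO3, acetone gives 2-bromo-4-[2-[3-(6-ethenyl-2,3-dimethoxyphenoxy)phenyl]ethyl]-1-methoxybenzene F2.
- 9-BBN adds to the vinyl group to give 9-[2-[2-[3-[2-(3-bromo-4-methoxyphenyl)ethyl]phenoxy]-3,4-dimethoxyphenyl]ethyl]-9-borabicyclo[3.3.1]nonane F3.
- F3 couples at the C–I bond of 4-iodophenol (Pd(dppf)Cl2, aq K3PO4, 40 °C, the hindered aryl bromide being slower) to give 4-[2-[2-[3-[2-(3-bromo-4-methoxyphenyl)ethyl]phenoxy]-3,4-dimethoxyphenyl]ethyl]phenol F4.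
- CuO, K2CO3, pyridine, 130 °C, 2 mM closes the ring to marchantin H tri-O-methyl ether F5.
- BBr3 as in step 8 cleaves all three methyl ethers, so the fallback comes back to the route at 16.

**Step 3 (B-alkyl coupling at an unactivated aryl chloride beside a styrene).** Slow oxidative addition or side reactions of the vinyl group could spoil it. If so, the C–D bridge is made before the diaryl ether, from an aryl bromide and with a tert-butyl ether on ring D. This fallback sets out from 1.
- 4-tert-Butoxystyrene and 9-BBN give 9-[2-(4-tert-butoxyphenyl)ethyl]-9-borabicyclo[3.3.1]nonane F6.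
- F6 couples with 3-bromophenol (Pd(dppf)Cl2, aq K3PO4) to give 3-[2-(4-tert-butoxyphenyl)ethyl]phenol F7.
- Ullmann coupling of F7 with 1 under the conditions of step 1 gives 2-[3-[2-(4-tert-butoxyphenyl)ethyl]phenoxy]-3,4-dimethoxybenzaldehyde F8.
- TFA, CH2Cl2, 0 °C removes the tert-butyl group before any acid-sensitive styrene is present and gives 2-[3-[2-(4-hydroxyphenyl)ethyl]phenoxy]-3,4-dimethoxybenzaldehyde F9.
- Wittig methylenation of F9 (2.3 equiv ylide) comes back to the route at 8.

**Step 4 (second B-alkyl coupling with a free, electron-rich bromophenol).** If hydroboration of 8 or transmetallation is poor, the A–B bridge is made by a Heck reaction and then reduced. This fallback sets out from 8. Heck coupling of 8 with 9 (Pd(OAc)2, P(o-tol)3, NaOAc, DMF, 110 °C) gives 2,6-dichloro-4-[(E)-2-[2-[3-[2-(4-hydroxyphenyl)ethyl]phenoxy]-3,4-dimethoxyphenyl]ethenyl]phenol F10. Diimide reduction (TsNHNH2, NaOAc, THF–H2O, reflux) saturates the stilbene without touching the C–Cl bonds and comes back to the route at 11.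

## Further compounds

F1 | step 6 | 2-bromo-4-[2-[3-(6-ethenyl-2,3-dimethoxyphenoxy)phenyl]ethyl]phenol | Oc1ccc(CCc2cccc(Oc3c(C=C)ccc(OC)c3OC)c2)cc1Br
F2 | step 6 | 2-bromo-4-[2-[3-(6-ethenyl-2,3-dimethoxyphenoxy)phenyl]ethyl]-1-methoxybenzene | COc1ccc(CCc2cccc(Oc3c(C=C)ccc(OC)c3OC)c2)cc1Br
F3 | step 6 | 9-[2-[2-[3-[2-(3-bromo-4-methoxyphenyl)ethyl]phenoxy]-3,4-dimethoxyphenyl]ethyl]-9-borabicyclo[3.3.1]nonane | COc1ccc(CCc2cccc(Oc3c(CCB4C5CCCC4CCC5)ccc(OC)c3OC)c2)cc1Br
F4 | step 6 | 4-[2-[2-[3-[2-(3-bromo-4-methoxyphenyl)ethyl]phenoxy]-3,4-dimethoxyphenyl]ethyl]phenol | COc1ccc(CCc2cccc(Oc3c(CCc4ccc(O)cc4)ccc(OC)c3OC)c2)cc1Br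
F5 | step 6 | marchantin H tri-O-methyl ether | COc1ccc2cc1Oc1ccc(cc1)CCc1ccc(OC)c(OC)c1Oc1cccc(c1)CC2
F6 | step 3 | 9-[2-(4-tert-butoxyphenyl)ethyl]-9-borabicyclo[3.3.1]nonane | CC(C)(C)Oc1ccc(CCB2C3CCCC2CCC3)cc1
F7 | step 3 | 3-[2-(4-tert-butoxyphenyl)ethyl]phenol | CC(C)(C)Oc1ccc(CCc2cccc(O)c2)cc1
F8 | step 3 | 2-[3-[2-(4-tert-butoxyphenyl)ethyl]phenoxy]-3,4-dimethoxybenzaldehyde | CC(C)(C)Oc1ccc(CCc2cccc(Oc3c(C=O)ccc(OC)c3OC)c2)cc1
F9 | step 3 | 2-[3-[2-(4-hydroxyphenyl)ethyl]phenoxy]-3,4-dimethoxybenzaldehyde | Oc1ccc(CCc2cccc(Oc3c(C=O)ccc(OC)c3OC)c2)cc1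
F10 | step 4 | 2,6-dichloro-4-[(E)-2-[2-[3-[2-(4-hydroxyphenyl)ethyl]phenoxy]-3,4-dimethoxyphenyl]ethenyl]phenol | Oc1ccc(CCc2cccc(Oc3c(/C=C/c4cc(Cl)c(O)c(Cl)c4)ccc(OC)c3OC)c2)cc1
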